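Read the ratio, not the amounts.

| flask | substrate | remark | time |
|---|---|---|---|
| cedar | 1.1 M | the very flask that is asked about, followed so far |  |
| birch | 1.7 M | run made earlier |  |
| flask | 1.1 M |  | 3.0 d |

cedar run (percent of the substrate charged)

| time / h | isomer of the product / % | target / % |
|---|---|---|
| 3.00 | 8 | 13 |
| 4.00 | 10 | 17 |
| 6.00 | 9 | 17 |
| 10.0 | 14 | 16 |
| 15.0 | 17 | 21 |
| 25.0 | 22 | 18 |
| 40.0 | 24 | 13 |

birch run (percent of the substrate charged)

| time / d | isomer of the product / % | target / % |
|---|---|---|
| 0.250 | 12 | 14 |
| 0.333 | 12 | 16 |
| 0.500 | 13 | 17 |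
| 0.833 | 20 | 15 |
| 1.25 | 21 | 13 |
| 2.08 | 24 | 8 |
| 3.00 | 28 | 5 |

(standard deviation of a reading: 1.5 percentage points)

1. ratio of isomer of the product to target at 8.0 min
2. ratio of isomer of the product to target at 3.0 h
3. ratio of isomer of the product to target at 3.0 d
4. which of isomer of the product and target there is more of at 3.0 d



Cedar stops at 40.0 h, but the question runs to 3.0 d, so cedar has to be carried forward, and birch, with its larger charge, was read at that very time. Birch can stand in for cedar if the charge leaves the ratio R, isomer of the product over target at a given time, unmoved. Cedar gives R = 1.85 at 40.0 h, and birch brackets that reading with 1.62 at 1.25 d and 3.00 at 2.08 d, so around that time the two runs can be read as one curve of R against time.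

The early cedar readings, up to 6.00 h, pool to R = 0.574 and show no climb, so this reckoning takes that value for both 8.0 min and 3.0 h. Birch's last pair gives 5.60, the end ratio R_e, isomer of the product over target at 3.00 d. Its target reading of 5% carries a scatter of 1.5 percentage points, so R_e is good to about 1.68, but it stands well above one, so the isomer of the product should lead.

The forecast, reasoning that “the target is converting to the isomer”, gave 0.5, 0.57 and 4.4 with isomer of the product ahead, ending lower than R_e.

The flask gives 0.536, 0.590 and 6.02, with isomer of the product ahead at 30.7% against 5.09% of target.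

    substrate ⇌ isomer of the product (K = 69.8, k = 8.60 × 10⁻⁶ s⁻¹)
    substrate ⇌ third isomer (K = 0.475, k = 1.62 × 10⁻⁵ s⁻¹)
    2 substrate → homo dimer (k = 1.15 × 10⁻⁵ M⁻¹ s⁻¹)
    target → over-reaction product (k = 9.38 × 10⁻⁶ s⁻¹)
    substrate ⇌ target (K = 2.10, k = 1.61 × 10⁻⁵ s⁻¹)

At 3.0 d in this flask, target is made at 0.224 of the rate at which it is used up, each step taken net. A neighbour flask with 0.28 M of substrate, a quarter of this charge, ends with 38.7% of isomer of the product against 30.7% here, and its ratio is 5.61. That ratio and the 6.02 of this flask each lie less than 1.68 from R_e = 5.60 .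

(Readings and results are calculated with made-up constants, noise included.)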